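Numbering used below: decalin C1–C10 as in labdanes (C4 gem-dimethyl, C5 ring-fusion CH, C8=C9 alkene, C10 angular carbon), chain C11–C18 from C9 to the ester carbon.
Retrosynthetic cuts: C14–C15 of the diene (Suzuki–Miyaura); the C13 methyl and C14–I (alkyne carboalumination); C9–C11 (Negishi coupling at a C9 enol triflate); then C1–C10 and C3–C4 together, which takes ring A apart into 6-methylcarvone and a three-carbon unit.
Enabling feature: in ring A three unsubstituted methylenes (C1–C2–C3) bridge the quaternary carbons C10 and C4, both bound to C5. C10 is alpha to C9 (a ketone before it becomes the alkene carbon) and C4 is a Me2C unit, so C10 can react as an enolate carbon and C4 as the tertiary radical of an isopropenyl group. This is the substitution pattern of carvone (C9=O, C8–Me, C5–isopropenyl).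
Forward order: ring B is (R)-carvone; ring A is annulated in one flask as a [3+3] process (SN2'-type alkylation, then hydrogen-atom-transfer radical closure); the chain is then grown from C9 (C11–C12 alkyne unit, C13/C14 by carboalumination, C15–C18 ester end by cross-coupling).
Stereochemistry: C5 comes from (R)-carvone; C10 is set by alkylation anti to the isopropenyl group (trans ring fusion, both methyl epimers converging); 13E by syn-carboalumination; 15E by cross-metathesis; C17 by auxiliary-controlled methylation.

Key step: step 2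

Remark: compound 3 is used as the C6 epimer mixture that the methylation gives (trans epimer drawn), and the sulfonyl-bearing ring carbon of 7, 9 and 12 is an epimer mixture; both centres are erased later (steps 2 and 5).

Step 1
Reactants: 1 (R)-(−)-carvone
Product: 3 (5R,6S)-2,6-dimethyl-5-(prop-1-en-2-yl)cyclohex-2-en-1-one (trans-6-methylcarvone), via carvone lithium dienolate 2 (not isolated)
Conditions: LDA, THF, −78 °C; MeI, −78 to 0 °C
Reagents that add atoms: iodomethane, CI
Why: Kinetic alpha'-deprotonation of the cross-conjugated enone gives the dienolate, which should be C-methylated mainly anti to the isopropenyl group (enolate alkylation); the new centre need not be clean because it is made planar again in step 2.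

Step 2
Reactants: 3 trans-6-methylcarvone; 4 2,3-bis(phenylsulfonyl)prop-1-ene
Product: 7 (4aS,8aS)-2,5,5,8a-tetramethyl-7-(phenylsulfonyl)-4a,5,6,7,8,8a-hexahydronaphthalen-1(4H)-one (both C7 epimers), via lithium dienolate 5 (not isolated), via allylated dienone 6 (not isolated)
Conditions: LDA (1.0 equiv), THF, −78 °C; cannulate into 4 (1.5 equiv), THF, −78 to 0 °C; then EtOH, Fe(acac)3 (30 mol %), PhSiH3 (3 equiv), 60 °C, same flask
Reagents that add atoms: none
Why: The kinetic alpha'-dienolate 5 adds to the CH2= terminus of 4 and the alpha-sulfonyl carbanion expels benzenesulfinate (addition–elimination, formally SN2'), which forms C1–C10 and leaves a fresh vinyl sulfone in 6; the iron hydride made from Fe(acac)3 and PhSiH3 then gives a hydrogen atom to the CH2 end of the isopropenyl group and the tertiary C4 radical adds to the vinyl sulfone terminus to form C3–C4, after which the alpha-sulfonyl radical is reduced and protonated. The closest known reaction types are the allylation of ketone enolates with 2-sulfonylallyl electrophiles and the hydrogen-atom-transfer initiated (Mukaiyama-type) Giese cyclisation of 1,1-disubstituted alkenes onto electron-poor alkenes, here run back to back as a [3+3] annulation with one three-carbon 1,3-dielectrophile. Ring A is the only ring closed and it closes in the 6-endo-trig radical mode, the first bond being intermolecular. The one lasting new stereocentre, C10 (C8a of 7), is set in the intermolecular alkylation by the C5 isopropenyl group, which lies pseudo-axial beside the methyl-bearing enolate carbon and sends the electrophile to the opposite face, so that C1 and C4 are trans and the ring closed through the non-stereogenic C4 must be trans-fused, while both C6 epimers of 3 converge on the same enolate; the sulfonyl-bearing carbon forms as a mixture and is erased in step 5. The step needs alpha'- over gamma-deprotonation (kinetic amide base at −78 °C), C- over O-alkylation and mono-addition (soft acceptor, dienolate added to excess 4), hydrogen-atom transfer to the electron-rich isopropenyl group and not to the enone or vinyl sulfone (polarity of the hydride), and 6-endo over 5-exo closure (attack on the unsubstituted terminus of an alpha-substituted acceptor).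

Step 3
Reactants: 7 bicyclic enone sulfone
Product: 9 (4aS,8aS)-2,5,5,8a-tetramethyl-7-(phenylsulfonyl)-3,4,4a,5,6,7,8,8a-octahydronaphthalen-1-yl trifluoromethanesulfonate, via lithium enolate 8 (not isolated)
Conditions: LiBH(s-Bu)3, THF, −78 °C; PhNTf2, −78 to 23 °C
Reagents that add atoms: N-phenylbis(trifluoromethanesulfonimide), O=S(=O)(N(c1ccccc1)S(=O)(=O)C(F)(F)F)C(F)(F)F
Why: Conjugate hydride delivery to the hindered carvone-type enone (1,4-reduction) should give regiospecifically the tetrasubstituted C9 enolate, which is O-sulfonylated to the enol triflate (reductive enolate trapping), with no stereocentre created.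

Step 4
Reactants: 9 enol triflate; 10 (4-bromobut-1-yn-1-yl)trimethylsilane
Product: 12 trimethyl{4-[(4aS,8aS)-2,5,5,8a-tetramethyl-7-(phenylsulfonyl)-3,4,4a,5,6,7,8,8a-octahydronaphthalen-1-yl]but-1-yn-1-yl}silane, via alkylzinc bromide 11 (not isolated)
Conditions: 10, Zn dust, I2 (cat.), DMA, 70 °C; then 9, Pd(dppf)Cl2 (5 mol %), THF/DMA, 60 °C
Reagents that add atoms: none
Why: Negishi sp2–sp3 coupling (oxidative addition of zerovalent palladium into the enol triflate, transmetalation from the primary alkylzinc, reductive elimination, the bidentate ligand holding back beta-hydride elimination) should install C11–C12 and fix the tetrasubstituted C8=C9 alkene in place.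

Step 5
Reactants: 12 silylalkyne sulfone
Product: 14 (4aS,8aS)-1-(but-3-yn-1-yl)-2,5,5,8a-tetramethyl-3,4,4a,5,6,7,8,8a-octahydronaphthalene, via desulfonylated silylalkyne 13 (not isolated)
Conditions: Na(Hg) (6% Na), MeOH/THF, −20 to 23 °C, then stirred at 23 °C until the NaOMe formed in the flask has cleaved the C–Si bond
Reagents that add atoms: none
Why: Electron-transfer reductive desulfonylation of the secondary alkyl phenyl sulfone removes the activating group from C2 and the methoxide generated in the same flask protodesilylates the alkyne, the tetrasubstituted alkene and the alkyne being inert to the amalgam.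

Step 6
Reactants: 14 terminal alkyne
Product: 16 (4aS,8aS)-1-[(E)-4-iodo-3-methylbut-3-en-1-yl]-2,5,5,8a-tetramethyl-3,4,4a,5,6,7,8,8a-octahydronaphthalene, via alkenylalane 15 (not isolated)
Conditions: AlMe3 (2 equiv), Cp2ZrCl2 (0.25 equiv), CH2Cl2, 0 to 23 °C; I2, THF, −30 to 0 °C
Reagents that add atoms: trimethylaluminium, C[Al](C)C; iodine, II
Why: Zirconium-catalysed syn-carboalumination (Negishi carboalumination) places methyl on the internal and aluminium on the terminal alkyne carbon on the same side and iodinolysis with retention should give the (E)-trisubstituted alkenyl iodide, so the C13=C14 geometry is set here.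

Step 7
Reactants: 17 but-3-enoic acid; 18 (R)-4-benzyloxazolidin-2-one
Product: 20 (R)-4-benzyl-3-(but-3-enoyl)oxazolidin-2-one, via mixed pivalic anhydride 19 (not isolated)
Conditions: PivCl, Et3N, THF, −20 °C; then 18, LiCl, −20 to 23 °C
Reagents that add atoms: none
Why: N-Acylation of the oxazolidinone through the mixed anhydride under LiCl/amine activation avoids strong base and with it migration of the beta,gamma-double bond into conjugation.

Step 8
Reactants: 20 butenoyl imide
Product: 22 (R)-4-benzyl-3-[(R)-2-methylbut-3-enoyl]oxazolidin-2-one, via sodium Z-dienolate 21 (not isolated)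
Conditions: NaHMDS, THF, −78 °C; MeI, −78 °C
Reagents that add atoms: iodomethane, CI
Why: In this oxazolidinone-auxiliary (Evans) alkylation the chelated Z-dienolate should be methylated at the alpha-carbon on the face opposite the benzyl group, which sets the (R) centre, and alpha-attack keeps the alkene out of conjugation.

Step 9
Reactants: 22 methylated imide
Product: 23 methyl (R)-2-methylbut-3-enoate
Conditions: MeMgBr, MeOH, 0 °C (MeOMgBr formed in the flask); the volatile ester is carried on as a CH2Cl2 solution
Reagents that add atoms: methanol, CO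
Why: Chelation-activated transesterification of the exocyclic imide carbonyl by methoxymagnesium bromide should release the methyl ester and the auxiliary under weakly basic conditions that leave the alpha-centre and the alkene position untouched.

Step 10
Reactants: 23 methyl (R)-2-methylbut-3-enoate; 24 4,4,5,5-tetramethyl-2-vinyl-1,3,2-dioxaborolane
Product: 25 methyl (R,E)-2-methyl-4-(4,4,5,5-tetramethyl-1,3,2-dioxaborolan-2-yl)but-3-enoate
Conditions: second-generation Grubbs catalyst (5 mol %), 24 (3 equiv), CH2Cl2, 40 °C
Reagents that add atoms: none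
Why: Olefin cross-metathesis between the alpha-branched terminal alkene and the vinylboronate, driven by loss of ethene, should give the (E)-alkenylboronate under thermodynamic control without touching the stereocentre.

Step 11
Reactants: 16 alkenyl iodide; 25 alkenylboronate
Product: 26 methyl (2R,3E,5E)-2,6-dimethyl-8-[(4aS,8aS)-2,5,5,8a-tetramethyl-3,4,4a,5,6,7,8,8a-octahydronaphthalen-1-yl]octa-3,5-dienoate
Conditions: Pd(PPh3)4 (10 mol %), TlOEt (1.5 equiv), THF/H2O (3:1), 23 °C
Reagents that add atoms: none
Why: Suzuki–Miyaura coupling of the (E)-alkenyl iodide with the (E)-alkenylboronate proceeds with retention at both partners to give the (3E,5E)-diene, the fast room-temperature thallium-base variant being chosen to spare the base-sensitive alpha-methyl beta,gamma-unsaturated ester.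

Compound list
1 | (R)-(−)-carvone, (5R)-2-methyl-5-(prop-1-en-2-yl)cyclohex-2-en-1-one | CC(=C)[C@@H]1CC=C(C)C(=O)C1 | starting material
2 | lithium (3R)-6-methyl-3-(prop-1-en-2-yl)cyclohexa-1,5-dien-1-olate (alpha'-dienolate of 1) | [Li]OC1=C[C@H](C(C)=C)CC=C1C | intermediate
3 | (5R,6S)-2,6-dimethyl-5-(prop-1-en-2-yl)cyclohex-2-en-1-one (trans-6-methylcarvone) | O=C1C(C)=CC[C@@H](C(C)=C)[C@@H]1C | intermediate
4 | 2,3-bis(phenylsulfonyl)prop-1-ene | C=C(CS(=O)(=O)c1ccccc1)S(=O)(=O)c1ccccc1 | starting material
5 | lithium (3S)-2,6-dimethyl-3-(prop-1-en-2-yl)cyclohexa-1,5-dien-1-olate (alpha'-dienolate of 3) | [Li]OC1=C(C)[C@H](C(C)=C)CC=C1C | intermediate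
6 | (5S,6S)-2,6-dimethyl-6-[2-(phenylsulfonyl)prop-2-en-1-yl]-5-(prop-1-en-2-yl)cyclohex-2-en-1-one | O=C1C(C)=CC[C@@H](C(C)=C)[C@]1(C)CC(=C)S(=O)(=O)c1ccccc1 | intermediate
7 | (4aS,8aS)-2,5,5,8a-tetramethyl-7-(phenylsulfonyl)-4a,5,6,7,8,8a-hexahydronaphthalen-1(4H)-one, C7 epimers | O=C1C(C)=CC[C@H]2C(C)(C)CC(S(=O)(=O)c3ccccc3)C[C@]12C | intermediate
8 | lithium (4aS,8aS)-2,5,5,8a-tetramethyl-7-(phenylsulfonyl)-3,4,4a,5,6,7,8,8a-octahydronaphthalen-1-olate | [Li]OC1=C(C)CC[C@H]2C(C)(C)CC(S(=O)(=O)c3ccccc3)C[C@]12C | intermediate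
9 | (4aS,8aS)-2,5,5,8a-tetramethyl-7-(phenylsulfonyl)-3,4,4a,5,6,7,8,8a-octahydronaphthalen-1-yl trifluoromethanesulfonate | O=S(=O)(OC1=C(C)CC[C@H]2C(C)(C)CC(S(=O)(=O)c3ccccc3)C[C@]12C)C(F)(F)F | intermediate
10 | (4-bromobut-1-yn-1-yl)trimethylsilane | C[Si](C)(C)C#CCCBr | starting material
11 | bromo[4-(trimethylsilyl)but-3-yn-1-yl]zinc | C[Si](C)(C)C#CCC[Zn]Br | intermediate
12 | trimethyl{4-[(4aS,8aS)-2,5,5,8a-tetramethyl-7-(phenylsulfonyl)-3,4,4a,5,6,7,8,8a-octahydronaphthalen-1-yl]but-1-yn-1-yl}silane | C[Si](C)(C)C#CCCC1=C(C)CC[C@H]2C(C)(C)CC(S(=O)(=O)c3ccccc3)C[C@]12C | intermediate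
13 | trimethyl{4-[(4aS,8aS)-2,5,5,8a-tetramethyl-3,4,4a,5,6,7,8,8a-octahydronaphthalen-1-yl]but-1-yn-1-yl}silane | C[Si](C)(C)C#CCCC1=C(C)CC[C@H]2C(C)(C)CCC[C@]12C | intermediate
14 | (4aS,8aS)-1-(but-3-yn-1-yl)-2,5,5,8a-tetramethyl-3,4,4a,5,6,7,8,8a-octahydronaphthalene | C#CCCC1=C(C)CC[C@H]2C(C)(C)CCC[C@]12C | intermediate
15 | dimethyl{(E)-2-methyl-4-[(4aS,8aS)-2,5,5,8a-tetramethyl-3,4,4a,5,6,7,8,8a-octahydronaphthalen-1-yl]but-1-en-1-yl}alumane | C[Al](C)/C=C(\C)CCC1=C(C)CC[C@H]2C(C)(C)CCC[C@]12C | intermediate
16 | (4aS,8aS)-1-[(E)-4-iodo-3-methylbut-3-en-1-yl]-2,5,5,8a-tetramethyl-3,4,4a,5,6,7,8,8a-octahydronaphthalene | I/C=C(\C)CCC1=C(C)CC[C@H]2C(C)(C)CCC[C@]12C | intermediate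
17 | but-3-enoic acid | C=CCC(=O)O | starting material
18 | (R)-4-benzyloxazolidin-2-one | O=C1OC[C@@H](Cc2ccccc2)N1 | starting material
19 | but-3-enoic pivalic anhydride | C=CCC(=O)OC(=O)C(C)(C)C | intermediate
20 | (R)-4-benzyl-3-(but-3-enoyl)oxazolidin-2-one | C=CCC(=O)N1C(=O)OC[C@H]1Cc1ccccc1 | intermediate
21 | sodium (1Z)-1-[(R)-4-benzyl-2-oxooxazolidin-3-yl]buta-1,3-dien-1-olate | [Na]O/C(=C\C=C)N1C(=O)OC[C@H]1Cc1ccccc1 | intermediate
22 | (R)-4-benzyl-3-[(R)-2-methylbut-3-enoyl]oxazolidin-2-one | C=C[C@@H](C)C(=O)N1C(=O)OC[C@H]1Cc1ccccc1 | intermediate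
23 | methyl (R)-2-methylbut-3-enoate | COC(=O)[C@H](C)C=C | intermediate
24 | 4,4,5,5-tetramethyl-2-vinyl-1,3,2-dioxaborolane | C=CB1OC(C)(C)C(C)(C)O1 | starting material
25 | methyl (R,E)-2-methyl-4-(4,4,5,5-tetramethyl-1,3,2-dioxaborolan-2-yl)but-3-enoate | COC(=O)[C@H](C)/C=C/B1OC(C)(C)C(C)(C)O1 | intermediate
26 | methyl (2R,3E,5E)-2,6-dimethyl-8-[(4aS,8aS)-2,5,5,8a-tetramethyl-3,4,4a,5,6,7,8,8a-octahydronaphthalen-1-yl]octa-3,5-dienoate | COC(=O)[C@H](C)/C=C/C=C(\C)CCC1=C(C)CC[C@H]2C(C)(C)CCC[C@]12C | target

Total step count: 11. Longest linear sequence: 7 steps (steps 1 to 6 and step 11).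

Steps most likely to fail

Step 2. The one-flask sequence may stall after the first bond: the vinyl sulfone unveiled by the alkylation can be consumed by a second dienolate or by re-addition of sulfinate in ethanol, and the iron hydride can be quenched by the amine and lithium salts carried over. The fallback splits the sequence and makes the radical another way. It sets out from the allylated dienone 6, isolated after aqueous work-up of the alkylation stage. HBr in AcOH at 0 °C adds in the Markovnikov sense to the isopropenyl group to give the tertiary bromide F1. Slow addition of Bu3SnH with AIBN in benzene at 80 °C then generates the same tertiary C4 radical by bromine-atom abstraction, and this closes in the 6-endo mode onto the vinyl sulfone. The fallback comes back to the route at 7.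

Step 4. Alkyl transfer to the enol triflate, flanked by the quaternary C10 and the C8 methyl group, may be slow, so that protodezincation or beta-hydride elimination takes over. The fallback brings the two carbons in by sp2–sp2 coupling followed by a displacement. It sets out from triflate 9. Stille coupling with tributyl(vinyl)stannane (Pd(PPh3)4, THF, 65 °C) should give the vinyl diene F2. 9-BBN adds only to the monosubstituted terminus and H2O2/NaOH gives the primary alcohol F3. PPh3, I2 and imidazole give the primary iodide F4. Displacement with lithium (trimethylsilyl)acetylide in THF/DMPU forms the C12–C13 bond and comes back to the route at 12.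

Step 11. The basic coupling medium may erode the C17 centre by enolisation or move the C15=C16 alkene into conjugation with the ester, and the boronate may protodeboronate. The fallback carries the stereocentre through the coupling at the alcohol oxidation level. It sets out from imide 22 and iodide 16. LiBH4 (THF, MeOH, 0 °C) cleaves the auxiliary to give the volatile alcohol (R)-2-methylbut-3-en-1-ol F5. Cross-metathesis with 24 gives the hydroxy alkenylboronate F6. The same palladium/thallium coupling with 16 gives the dienol F7, which has no acidic C–H at the stereocentre. Dess–Martin periodinane (NaHCO3, 0 °C) gives the aldehyde F8, used at once, and NaClO2/NaH2PO4/2-methyl-2-butene gives the acid F9. Trimethylsilyldiazomethane in MeOH/toluene then gives 26, where the fallback comes back to the route.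

Further compounds
F1 | step 2 | (5R,6S)-5-(2-bromopropan-2-yl)-2,6-dimethyl-6-[2-(phenylsulfonyl)prop-2-en-1-yl]cyclohex-2-en-1-one | O=C1C(C)=CC[C@@H](C(C)(C)Br)[C@]1(C)CC(=C)S(=O)(=O)c1ccccc1
F2 | step 4 | (4aS,8aS)-1-ethenyl-2,5,5,8a-tetramethyl-7-(phenylsulfonyl)-3,4,4a,5,6,7,8,8a-octahydronaphthalene | C=CC1=C(C)CC[C@H]2C(C)(C)CC(S(=O)(=O)c3ccccc3)C[C@]12C
F3 | step 4 | 2-[(4aS,8aS)-2,5,5,8a-tetramethyl-7-(phenylsulfonyl)-3,4,4a,5,6,7,8,8a-octahydronaphthalen-1-yl]ethan-1-ol | OCCC1=C(C)CC[C@H]2C(C)(C)CC(S(=O)(=O)c3ccccc3)C[C@]12C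
F4 | step 4 | (4aS,8aS)-1-(2-iodoethyl)-2,5,5,8a-tetramethyl-7-(phenylsulfonyl)-3,4,4a,5,6,7,8,8a-octahydronaphthalene | ICCC1=C(C)CC[C@H]2C(C)(C)CC(S(=O)(=O)c3ccccc3)C[C@]12C
F5 | step 11 | (R)-2-methylbut-3-en-1-ol | OC[C@H](C)C=C
F6 | step 11 | (R,E)-2-methyl-4-(4,4,5,5-tetramethyl-1,3,2-dioxaborolan-2-yl)but-3-en-1-ol | OC[C@H](C)/C=C/B1OC(C)(C)C(C)(C)O1
F7 | step 11 | (2R,3E,5E)-2,6-dimethyl-8-[(4aS,8aS)-2,5,5,8a-tetramethyl-3,4,4a,5,6,7,8,8a-octahydronaphthalen-1-yl]octa-3,5-dien-1-ol | OC[C@H](C)/C=C/C=C(\C)CCC1=C(C)CC[C@H]2C(C)(C)CCC[C@]12C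
F8 | step 11 | (2R,3E,5E)-2,6-dimethyl-8-[(4aS,8aS)-2,5,5,8a-tetramethyl-3,4,4a,5,6,7,8,8a-octahydronaphthalen-1-yl]octa-3,5-dienal | O=C[C@H](C)/C=C/C=C(\C)CCC1=C(C)CC[C@H]2C(C)(C)CCC[C@]12C
F9 | step 11 | (2R,3E,5E)-2,6-dimethyl-8-[(4aS,8aS)-2,5,5,8a-tetramethyl-3,4,4a,5,6,7,8,8a-octahydronaphthalen-1-yl]octa-3,5-dienoic acid | OC(=O)[C@H](C)/C=C/C=C(\C)CCC1=C(C)CC[C@H]2C(C)(C)CCC[C@]12C
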